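The readings are simulated on assumed constants; the scatter is artificial.

In a one-step world, product is made at a rate that goes as a power of the partner, and that power, the order in partner, is a slope on logarithms.

| flask | substrate | partner | free catalyst | remark | time |
|---|---|---|---|---|---|
| east | 0.50 M | 0.50 M (in portions, 3) | 10 mM | run made earlier; portions every 1.5 min |  |
| north-west | 0.50 M | 2 M (in portions, 3) | 10 mM | run made earlier; portions every 1.5 min |  |
| dawn | 0.50 M | 1.00 M (in portions, 3) | 10 mM | the portions of partner follow each other after 1.5 min, the first at the start | 2.0 h |
| midnight | 0.50 M | 1.00 M (in portions, 3) | 10 mM | the portions of partner follow each other after 3.0 min, the first at the start | 2.0 h |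
| autumn | 0.50 M | 1.00 M (in portions, 3) | 10 mM | the portions of partner follow each other after 6.0 min, the first at the start | 2.0 h |

| run | time / h | product / % | substrate / % |
|---|---|---|---|
| east | 0.200 | 3 | 95 |
| east | 0.667 | 11 | 88 |
| east | 1.00 | 14 | 86 |
| east | 1.50 | 24 | 78 |
| east | 2.50 | 37 | 67 |
| north-west | 0.200 | 6 | 92 |
| north-west | 0.667 | 26 | 79 |
| north-west | 1.00 | 36 | 65 |
| north-west | 1.50 | 48 | 50 |
| north-west | 2.50 | 75 | 28 |

(each reading ± 1.5 percentage points)

1. amount of product at the end, in percent of the substrate charged for dawn, midnight, autumn, in this order
2. how the row runs (hardly changes / rises all the way / falls, then rises / falls all the way / rises, then falls)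

- the analysis behind the earlier runs scatters by 1.5 percentage points, standard deviation
- "hardly changes" means that all values lie within two and a half points (for a concentration: within two and a half percent of the largest)

I start from the last readings of the north-west and east runs, which have the same gap between portions as dawn. Like every reading, they carry the scatter of 1.5 percentage points.

order = log of 2.03 over log of 4.00 = 0.307 / 0.602 = 0.510

Both product lines run roughly straight, so I scale east to dawn's partner charge and time:

dawn = 37.0% × 2.00^0.510 × 0.800 = 0.421 of the charge

Now the portions. During the first gap, the partner added is a third of its charge, and during the second gap 0.667 of it. Each gap therefore runs below full rate. The lost time is the full-rate time that these gaps cost. For autumn: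

lost time = 0.1 h × (2 − 0.571 − 0.813) = 0.0615 h

Dawn has already paid its share of this, so autumn falls below dawn by:

0.421 × 0.0461 h / 2.0 h = 0.00973 of the charge

The weak link is the order, which hangs on one pair of readings. Summing all the product readings of each run gives a sturdier slope:

order = 0.551, dawn = 0.434, lost time in autumn = 0.0654 h

My reckoning therefore commits to 0.434 for dawn and 0.423 for autumn, a row that hardly changes.

The forecast, reasoned separately, gave 43%, 42.5% and 42%, so hardly changes, holding that “the slowest schedule loses about 0.06 h of full-rate time”.

The flasks gave 45.2%, 44.8% and 44.1%: the row hardly changes.

    partner + free catalyst ⇌ catalyst intermediate A (K = 0.320 /M, k = 2.00 /M/min)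
    catalyst intermediate A ⇌ catalyst intermediate B (K = 2.80, k = 2.20 /min)
    substrate + catalyst intermediate B → catalyst intermediate C (k = 3.30 /M/min)
    catalyst intermediate C → released group + catalyst intermediate D (k = 140 /min)
    catalyst intermediate D → catalyst intermediate E (k = 2.30 /min)
    catalyst intermediate E → free catalyst + product (k = 240 /min)

At the end of dawn, partner and free catalyst relax towards balance with catalyst intermediate A with a half-life of 0.0888 min, far shorter than the 1.5 min between dawn's portions, while substrate's half-life by its step with catalyst intermediate B is 2.1 h, far longer than autumn's lost time of 0.0615 h to 0.0654 h. Autumn ended 1.1 points below dawn, against 1.1 points reckoned with the summed order. Midnight's lost time is 0.0327 h, which at a full rate of 0.217 /h gives 1.46% of the charge by 0.100 h, and midnight held 1.37% then.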